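Readings and results come from a simulation from invented constants; the scatter is artificial.

The north-east run puts nearly all of its free monomer into chains by 8.00 d, while the east run, with more transfer agent (21 mM against 5.6 mM), reaches 78% at 8.00 d.

| setting | north-east | east | birch | larch |
|---|---|---|---|---|
| free monomer | 0.80 M | 0.80 M | 0.80 M | 0.80 M |
| transfer agent | 5.6 mM | 21 mM | 8.00 mM | 25.0 mM |
| initiator | 54 mM | 54 mM | 54 mM | 54 mM |
| impurity | 50 mM | 50 mM | 50 mM | 50 mM |
| remark | run made earlier | run made earlier |  |  |
| time |  |  | 10 d | 10 d |

| run | time / d | monomer in chains / % |
|---|---|---|
| north-east | 0.625 | 32 |
| north-east | 1.25 | 50 |
| north-east | 3.00 | 77 |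
| north-east | 8.00 | 98 |
| east | 1.67 | 36 |
| east | 4.00 | 57 |
| east | 5.00 | 63 |
| east | 8.00 | 78 |

(scatter of a reading: 1.5 percentage points)

- the average divides the monomer in chains by the number of chains begun, living and dead together
- the numbers in the tables scatter with a standard deviation of 1.5 percentage points
- the earlier runs do not show the number of chains; that part of a forecast is a guess

* which of the two ends with the longer chains by the average number of monomer units in a chain (chains begun, living or dead) ("neither" if they lie within 10%) (birch / larch / neither)
* average number of monomer units in a chain (chains begun, living or dead) at the end, birch
* average number of monomer units in a chain (chains begun, living or dead) at the end, larch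

The average length is monomer in chains over chains begun, so the reckoning turns on the share of the charged initiator that begins a chain, here called the chain share. Two extreme flasks bound it. In the first, every initiator begins a chain, and complete uptake gives 14.8 units. In the second, the whole charge of impurity takes up initiator first. That leaves a share of 0.0741 and 200 units.

Suppose each transfer agent ends one growing chain, and uptake follows the growing ends that remain, pseudo-first-order in free monomer. Then the second extreme fails: its share lies below the east run's agent share of 0.389, yet the east run was still climbing from 63% to 78%. The real share lies between that value and the first extreme.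

The two runs locate it. The slope of minus ln(fraction free) is 0.477 d⁻¹ in the north-east run and 0.168 d⁻¹ in the east run. Each slope is proportional to the chain share minus the agent share, which gives a chain share of 0.543, a reading with the scatter of the runs. 1.08 d⁻¹ is the slope per unit of share left.

Leaving out the small early offset, birch reaches 98.6% and 26.9 units, and larch reaches 58.2% and 15.9 units. My reckoning therefore favours birch.

The forecast also names birch, but with fewer units than this reckoning, 12.6 for birch and 8 for larch, and its note reads “Chain count is the guess.”

The flask gives birch, with 29.2 units in birch and 17.7 in larch.

    free monomer + initiator → living end + monomer in chains (k = 0.0160 L mol⁻¹ min⁻¹)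
    free monomer + living end → monomer in chains + living end, rate k2*[living end]*[free monomer] (k = 0.0160 L mol⁻¹ min⁻¹)
    living end + transfer agent → dead chain (kL = 0.100 L mol⁻¹ min⁻¹)
    initiator → spent initiator A (k = 4.00 × 10⁻⁴ min⁻¹)
    initiator + impurity → spent initiator B (k = 0.340 L mol⁻¹ min⁻¹)

In birch, living end and dead chain together stand at 0.501 of the initiator charge, beside the 0.543 read from the runs. The neighbour is birch with 0.032 M of initiator, and it ends with 82.4% monomer in chains. The chain share of 0.543 gives it 37.9 units. In that neighbour, living end and dead chain stand at 0.467 of its initiator charge, and its average is 44.1 units.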